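The readings were computed from invented constants.

**Amounts charged.** Six flasks share one charge of substrate, coupling partner and added ligand, and they differ in the amount of free catalyst.

all flasks: substrate 0.069 M; coupling partner 1.05 equiv; added ligand 0.95 mM

|  | free catalyst | remark | time |
|---|---|---|---|
| alder | 0.13 mol% | run made earlier |  |
| elm | 1.2 mol% | run made earlier |  |
| north-west | 0.25 mol% |  | 30 h |
| north-east | 0.5 mol% |  | 30 h |
| south | 1 mol% |  | 30 h |
| west | 2 mol% |  | 30 h |

| alder: time / h | alder: target / % | elm: time / h | elm: target / % |
|---|---|---|---|
| 4.00 | 0.7 | 4.00 | 3.5 |
| 8.00 | 0.7 | 8.00 | 7.2 |
| 12.0 | 0.6 | 12.0 | 11.5 |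
| 15.0 | 1.2 | 15.0 | 14.1 |

(readings scatter by 0.3 percentage points)

- the numbers in the tables scatter by 0.3 percentage points (one standard deviation)
- steps thought possible: coupling partner + free catalyst <-> catalyst intermediate A; catalyst intermediate A -> catalyst intermediate B; substrate + catalyst intermediate B <-> catalyst intermediate C; catalyst intermediate C <-> free catalyst + target; free catalyst + added ligand <-> idle complex; free catalyst + target -> free catalyst + over-reaction product
- "hardly changes" means that all values lie within two and a half points (for a concentration: within two and a half percent of the largest)

1. amount of target at the end, in percent of the substrate charged for north-west, north-east, south, west, in this order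
2. the shape of the row from first to last (hardly changes / rises, then falls / rises all the way / falls all the way / falls, then rises)

**Time constant.** A line through the origin over a run's readings gives a time constant, the time in which that slope would use the whole substrate: 107 h for elm, and 1340 h for alder. The alder value is weak, since its highest reading is 1.2% against a scatter of 0.3 percentage points.

**Catalyst order.** I carry one reading: the order in catalyst, the slope of log rate against log loading, which comes to 1.14. An order above one would fit added ligand holding catalyst in a fast pairing and freeing a larger share as loading rises; elm is charged with 0.828 mM of catalyst against 0.95 mM of ligand.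

**The bracket.** For the south flask, the order turns elm's time constant into 131 h, and 30 h is about a quarter of that. From above, a rate that never falls gives 22.9%. From below, a rate falling in step with substrate gives 20.4%. Elm shows no bend within the scatter, so I cannot choose between them and hold the gap of 2.5 points. These edges are estimates, and both lean on the weak alder value. With a positive order, I expect the row to rise.

The forecast, from the same two runs, gives 4.4%, 9.6%, 22% and 50%, a row that rises all the way, on the ground “that higher loadings partly titrate it”, and its south value stands inside my bracket.

**South checked.** The flasks give 4.21%, 9.06%, 20.6% and 44.7%, so the row rises all the way. South's 20.6% stands 0.20 points above my lower edge, with 78.4% of its substrate left at the end.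

    coupling partner + free catalyst ⇌ catalyst intermediate A (K = 21.0 M⁻¹, k = 0.160 M⁻¹ s⁻¹)
    catalyst intermediate A → catalyst intermediate B (k = 0.00260 s⁻¹)
    substrate + catalyst intermediate B ⇌ catalyst intermediate C (K = 20.0 M⁻¹, k = 0.0820 M⁻¹ s⁻¹)
    catalyst intermediate C ⇌ free catalyst + target (K = 0.230 M, k = 0.00210 s⁻¹)
    free catalyst + added ligand ⇌ idle complex, settled at all times (K = 16000 M⁻¹)
    free catalyst + target → free catalyst + over-reaction product (k = 0.0150 M⁻¹ s⁻¹)

**West again.** Beyond elm's loading, the same order gives the west flask a time constant of 59.6 h, and so edges of 39.5% and 50.3%. West ends between them at 44.7% of target, with 6.49% of over-reaction product and 48.7% of substrate left.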